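- A small charge of catalyst raises one question: how many substrate molecules does each catalyst turn before the product stops growing?

| setting | Tuesday's | Wednesday's | flask |
|---|---|---|---|
| left-handed substrate | 13 mM | 30 mM | 20 mM |
| right-handed substrate | 13 mM | 30 mM | 20 mM |
| gas | 1.6 mM (held) | 1.6 mM (held) | 1.6 mM (held) |
| free catalyst | 40 µM | 40 µM | 40 µM |
| remark | run made earlier | run made earlier |  |
| time |  |  | 2.5 d |

- Tuesday's (time / d: left-handed product / %, right-handed product / %): 0.500: 11.3, 32.7; 1.04: 10.9, 32.4; 1.67: 10.8, 31.6; 2.08: 11.3, 31.6; 2.50: 11.3, 32.1
- Wednesday's (time / d: left-handed product / %, right-handed product / %): 0.500: 13.1, 36.8; 1.04: 13.2, 36.8; 1.67: 13.1, 37.0; 2.08: 12.7, 37.3; 2.50: 12.8, 37.3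

(scatter of a reading: 0.5 percentage points)

- excess of left-handed product over right-handed product in the product at 6.0 h
- excess of left-handed product over right-handed product in the product at 2.5 d
- part of the left-handed substrate and right-handed substrate charged together that has reacted at 2.5 d

- free catalyst is single-handed; left-handed substrate and right-handed substrate are mirror images of each other, charged as a racemate, each of them at the stated concentration
- the earlier runs were read with a standard deviation of 0.5 percentage points
- at the start none of the gas is in solution
- an excess is below zero if the other one leads

- From the first reading on, the two runs show little change with time: the reacted part reads 44.0% at 0.500 d and 43.4% at 2.50 d on Tuesday, and 49.9% and 50.1% at those times on Wednesday.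
- Catalyst and gas need no correction, since they stand at 40 µM and 1.6 mM in both runs and in the flask.
- The substrate charge does count: the mean reacted part rises from 43.2% on Tuesday to 50.0% on Wednesday.
- The reading scatter of 0.5 percentage points is smaller than that gap of 6.8 points, so the gap can be used.
- I divide the reacted part of the charge by the part of the charge that is catalyst, which gives 281 on Tuesday and 750 on Wednesday.
- A straight log-log line through these two runs gives the flask's turnover number, 466, so I expect 46.6% reacted in the flask.
- The forecast gives −50%, −48.3% and 46.5%, holding that “the reaction has died rather than run out of substrate”.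
- The flask gives −52.8% at 6.0 h, then −48.8% and 46.8% at 2.5 d.

    free catalyst + left-handed substrate ⇌ catalyst intermediate A (K = 16.0 /M, k = 1.10 × 10⁵ /M/h)
    free catalyst + right-handed substrate ⇌ catalyst intermediate B (K = 290 /M, k = 1.20 × 10⁵ /M/h)
    reagent + catalyst intermediate A → free catalyst + left-handed product (k = 3.20 × 10⁶ /M/h)
    reagent + catalyst intermediate B → free catalyst + right-handed product (k = 1.20 × 10⁶ /M/h)
    gas ⇌ reagent, rate k5*(csat - [reagent]) (kL = 2.10 /h)
    reagent + free catalyst → spent catalyst A (k = 2700 /M/h)
    2 free catalyst → spent catalyst B (k = 77000 /M/h)

- The flask's turnover number is 468, against my 466. The neighbour flask has 0.010 mM of free catalyst, a quarter of the flask's, and the same substrate charge, so an unchanged turnover number gives 11.6% reacted. It reacts 23.5%, a turnover number of 942, twice the flask's. The neighbour ends with spent catalyst A at 83.6% of its catalyst, against 41.9% in the flask.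

The numbers in the tables come from a simulation for an exercise, and the scatter is random.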